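**Plan**

- Retrosynthetic cuts: O1–C2 (oxa-Michael closure of ring C); C3–C4 and C4–C4a (alkenyl addition to a C4a aldehyde made by ortho-formylation); ring A at C8–C8a and C6–C7 (cyclobutenone plus ynol ether); the cyclobutenone at C4a–C5 and C6–C8a (ketene plus silyl ynol ether); the side chain between its stereocentre and CH2CO2R (auxiliary alkylation).
- Forward order: side-chain stereocentre, silyl ynol ether, four-membered ring, ring A, C4a acyl group, ring C, then release of the acid and the C5 hydroxyl.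
- Enabling feature: ring A (C4a, C5, C6, C7, C8, C8a) is hexasubstituted, with oxygen on C5, C7 and C8a alternating with carbon on C4a, C6 and C8. The benzannulation delivers the three oxygens already differentiated (C8a–OH from the ketene carbonyl, C7–OMe from the ynol ether, C5–OSi from the cyclobutenone) and leaves C4a as the only CH.
- Stereochemistry: the side-chain centre (R) comes from Evans alkylation and is carried through with retention; C2 (S) comes from a quinidine-catalysed oxa-Michael addition; C3 (R, cis) comes from kinetic protonation of the resulting enol.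

Key step: step 7

Remark (assumption): quinine is taken to give the 2R series with related o-tigloylphenols, so its pseudoenantiomer quinidine is specified for 2S in step 11; if the sense proves opposite, quinine takes its place.

**Route**

Step 1
Reactants: 1 (4S)-4-benzyl-1,3-oxazolidin-2-one; 2 heptanoyl chloride
Product: 3 (4S)-4-benzyl-3-heptanoyl-1,3-oxazolidin-2-one
Conditions: Et3N, DMAP (cat.), CH2Cl2, 0 °C to rt
Reagents that add atoms: none
Why: DMAP-catalysed N-acylation of the oxazolidinone by the acid chloride is the standard entry to an Evans imide.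

Step 2
Reactants: 3 (4S)-4-benzyl-3-heptanoyl-1,3-oxazolidin-2-one; 4 tert-butyl bromoacetate
Product: 6 tert-butyl (3R)-3-[(4S)-4-benzyl-2-oxo-1,3-oxazolidine-3-carbonyl]octanoate, via sodium Z-enolate 5 (not isolated)
Conditions: NaN(SiMe3)2, THF, −78 °C; then 4, −78 to −40 °C
Reagents that add atoms: none
Why: Evans asymmetric alkylation, in which the chelated Z-enolate is alkylated on the face opposite the benzyl group and so sets the (R) centre that becomes the benzylic carbon of the side chain.

Step 3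
Reactants: 6 tert-butyl (3R)-3-[(4S)-4-benzyl-2-oxo-1,3-oxazolidine-3-carbonyl]octanoate
Product: 7 4-tert-butyl 1-ethyl (2R)-2-pentylbutanedioate
Conditions: LiOEt, EtOH/THF, 0 °C
Reagents that add atoms: lithium ethoxide, CCO[Li]
Why: Exocyclic alkoxide cleavage (transesterification) of the imide releases the auxiliary at 0 °C without touching the hindered tert-butyl ester or the α-centre.

Step 4
Reactants: 7 4-tert-butyl 1-ethyl (2R)-2-pentylbutanedioate
Product: 10 tert-butyl (3R)-3-[2-(triisopropylsilyloxy)ethynyl]octanoate, via lithium dibromoenolate 8 (not isolated), via lithium ynolate 9 (not isolated)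
Conditions: CH2Br2, lithium 2,2,6,6-tetramethylpiperidide (3.2 equiv), THF, −78 °C; n-BuLi, −78 to 0 °C; i-Pr3SiCl, 0 °C to rt
Reagents that add atoms: dibromomethane, BrCBr; chlorotriisopropylsilane, CC(C)[Si](Cl)(C(C)C)C(C)C
Why: Kowalski ynolate formation with O-silylation, in which LiCHBr2 adds to the ethyl ester, Br–Li exchange of enolate 8 triggers 1,2-migration of the stereogenic carbon with retention to ynolate 9, and the surplus amide base holds the tert-butyl ester as its lithium enolate so that n-BuLi does not attack it.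

Step 5
Reactants: 10 tert-butyl (3R)-3-[2-(triisopropylsilyloxy)ethynyl]octanoate
Product: 11 tert-butyl (3R)-3-[4-oxo-2-(triisopropylsilyloxy)cyclobut-1-en-1-yl]octanoate
Conditions: CH2=C=O (gas), CH2Cl2, 0 °C to rt
Reagents that add atoms: ketene, C=C=O
Why: Ketene–silyl ynol ether [2+2] cycloaddition, in which the nucleophilic alkyne carbon remote from oxygen bonds to the ketene carbonyl carbon and so places the side chain on C2 and the silyloxy group on C3 of the cyclobutenone.

Step 6
Reactants: 12 chloroacetaldehyde dimethyl acetal; 13 1-bromo-3-methylbut-2-ene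
Product: 15 1-methoxy-5-methylhex-4-en-1-yne, via lithium methoxyacetylide 14 (not isolated)
Conditions: Et2NH, n-BuLi (3 equiv each), THF, 0 °C; then 13, DMPU, −78 °C to rt
Reagents that add atoms: none
Why: Double elimination (methanol, then HCl) from the chloroacetal gives the alkoxyacetylide, which is alkylated by SN2 reaction at the primary allylic bromide.

Step 7
Reactants: 11 tert-butyl (3R)-3-[4-oxo-2-(triisopropylsilyloxy)cyclobut-1-en-1-yl]octanoate; 15 1-methoxy-5-methylhex-4-en-1-yne (1.5 equiv)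
Product: 20 tert-butyl (3R)-3-[4-hydroxy-2-methoxy-3-(3-methylbut-2-enyl)-6-(triisopropylsilyloxy)phenyl]octanoate, via silyloxyvinylketene 16 (not isolated), via 4-vinylcyclobutenone 17 (not isolated), via dienylketene 18 (not isolated), via cyclohexadienone 19 (not isolated)
Conditions: toluene, 80 °C then 110 °C, sealed tube
Reagents that add atoms: none
Why: Thermal four-electron electrocyclic opening of 11 gives ketene 16, which adds ynol ether 15 in a [2+2] cycloaddition to give 17; a second four-electron opening gives dienylketene 18, and six-electron electrocyclisation followed by tautomerisation of dienone 19 gives phenol 20. The closest known reaction type is the Danheiser benzannulation of cyclobutenones with alkoxyalkynes; the 3-silyloxy group is an uncommon donor on the cyclobutenone that should slow the first opening, hence the staged heating. Ring A is the only ring closed, by thermal disrotatory 6π electrocyclisation that re-forms C4a–C8a after C8–C8a and C6–C7 have been made in the [2+2] step. No stereocentre is created, and the side-chain centre lies outside the reacting π system and is not enolisable under these neutral conditions. The step needs one orientation of the ketene–alkyne cycloaddition, and polarity secures it: the alkyne carbon remote from methoxy attacks the ketene carbonyl carbon, so prenyl ends ortho and methoxy meta to the new hydroxyl. The three oxygens therefore emerge differentiated (free C8a–OH, C7–OMe, C5–OSi) and C4a is the only unsubstituted position.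

Step 8
Reactants: 20 tert-butyl (3R)-3-[4-hydroxy-2-methoxy-3-(3-methylbut-2-enyl)-6-(triisopropylsilyloxy)phenyl]octanoate
Product: 22 tert-butyl (3R)-3-[3-formyl-4-hydroxy-6-methoxy-5-(3-methylbut-2-enyl)-2-(triisopropylsilyloxy)phenyl]octanoate, via hydroxymethylphenol 21 (not isolated)
Conditions: MgCl2, Et3N, (CH2O)n, THF, reflux
Reagents that add atoms: formaldehyde (as paraformaldehyde), C=O
Why: Casnati–Skattebøl ortho-formylation, in which the magnesium phenoxide delivers formaldehyde to the only free ortho position (C4a) and a second formaldehyde oxidises the benzylic alkoxide, under basic conditions that spare the o-prenylphenol, the silyl ether and the tert-butyl ester.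

Step 9
Reactants: 22 tert-butyl (3R)-3-[3-formyl-4-hydroxy-6-methoxy-5-(3-methylbut-2-enyl)-2-(triisopropylsilyloxy)phenyl]octanoate; 23 (E)-2-bromobut-2-ene
Product: 25 tert-butyl (3R)-3-[4-hydroxy-3-[(E)-1-hydroxy-2-methylbut-2-enyl]-6-methoxy-5-(3-methylbut-2-enyl)-2-(triisopropylsilyloxy)phenyl]octanoate (both carbinol epimers), via alkenyllithium 24 (not isolated)
Conditions: LiN(SiMe3)2, THF, −78 °C; then 24 (from 23, t-BuLi, Et2O, −78 °C); AcOH, −78 °C
Reagents that add atoms: none
Why: 1,2-Addition of an alkenyllithium made by stereoretentive Br–Li exchange to the aldehyde of the lithium phenoxide at −78 °C, where the tert-butyl ester is inert and the cold quench forestalls O-to-O silyl migration; the new carbinol centre is left uncontrolled because it is oxidised in the next step.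

Step 10
Reactants: 25 tert-butyl (3R)-3-[4-hydroxy-3-[(E)-1-hydroxy-2-methylbut-2-enyl]-6-methoxy-5-(3-methylbut-2-enyl)-2-(triisopropylsilyloxy)phenyl]octanoate
Product: 26 tert-butyl (3R)-3-[4-hydroxy-6-methoxy-3-[(E)-2-methylbut-2-enoyl]-5-(3-methylbut-2-enyl)-2-(triisopropylsilyloxy)phenyl]octanoate
Conditions: MnO2, CH2Cl2, rt
Reagents that add atoms: none
Why: MnO2 oxidation of the doubly activated (benzylic and allylic) alcohol gives the o-hydroxyaryl tigloyl ketone under neutral conditions before the labile carbinol can ionise.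

Step 11
Reactants: 26 tert-butyl (3R)-3-[4-hydroxy-6-methoxy-3-[(E)-2-methylbut-2-enoyl]-5-(3-methylbut-2-enyl)-2-(triisopropylsilyloxy)phenyl]octanoate
Product: 27 tert-butyl (3R)-3-[(2S,3R)-7-methoxy-2,3-dimethyl-8-(3-methylbut-2-enyl)-4-oxo-5-(triisopropylsilyloxy)-2,3-dihydrochromen-6-yl]octanoate
Conditions: quinidine (20 mol%), PhCl, rt
Reagents that add atoms: none
Why: Cinchona-alkaloid-catalysed asymmetric intramolecular oxa-Michael addition (6-endo-trig), in which the alkaloid-bound phenoxide O8a adds to one face of the (E)-enone to set C2 (S) and the enol is protonated under kinetic control anti to the new C2 methyl to give the cis C3 (R) centre, the C5 oxygen being kept silylated so that only O8a can close the ring.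

Step 12
Reactants: 27 tert-butyl (3R)-3-[(2S,3R)-7-methoxy-2,3-dimethyl-8-(3-methylbut-2-enyl)-4-oxo-5-(triisopropylsilyloxy)-2,3-dihydrochromen-6-yl]octanoate
Product: 28 (3R)-3-[(2S,3R)-7-methoxy-2,3-dimethyl-8-(3-methylbut-2-enyl)-4-oxo-5-(triisopropylsilyloxy)-2,3-dihydrochromen-6-yl]octanoic acid
Conditions: CF3CO2H/CH2Cl2 (1:4), 0 °C
Reagents that add atoms: none
Why: Acidolysis of the tert-butyl ester with loss of isobutene under non-enolising conditions, the C5 silyl ether being retained so that the acid cannot lactonise onto O5, while the prenyl olefin, flanked only by ether oxygens, should survive brief cold acid.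

Step 13
Reactants: 28 (3R)-3-[(2S,3R)-7-methoxy-2,3-dimethyl-8-(3-methylbut-2-enyl)-4-oxo-5-(triisopropylsilyloxy)-2,3-dihydrochromen-6-yl]octanoic acid
Product: 29 (3R)-3-[(2S,3R)-5-hydroxy-7-methoxy-2,3-dimethyl-8-(3-methylbut-2-enyl)-4-oxo-2,3-dihydrochromen-6-yl]octanoic acid
Conditions: HF·pyridine, THF, 0 °C to rt
Reagents that add atoms: none
Why: Fluoride cleavage of the aryl silyl ether in a mildly acidic, non-basic medium preserves the epimerisable cis C3 centre and frees the C5 hydroxyl, which is held by the hydrogen bond to the C4 carbonyl.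

**Compound list**

1 | (4S)-4-benzyl-1,3-oxazolidin-2-one | O=C1N[C@@H](Cc2ccccc2)CO1 | starting material
2 | heptanoyl chloride | CCCCCCC(=O)Cl | starting material
3 | (4S)-4-benzyl-3-heptanoyl-1,3-oxazolidin-2-one | CCCCCCC(=O)N1[C@@H](Cc2ccccc2)COC1=O | intermediate
4 | tert-butyl bromoacetate | CC(C)(C)OC(=O)CBr | starting material
5 | sodium (Z)-enolate of 3 | CCCCC/C=C(\[O-])N1[C@@H](Cc2ccccc2)COC1=O.[Na+] | intermediate (not isolated)
6 | tert-butyl (3R)-3-[(4S)-4-benzyl-2-oxo-1,3-oxazolidine-3-carbonyl]octanoate | CCCCC[C@H](CC(=O)OC(C)(C)C)C(=O)N1[C@@H](Cc2ccccc2)COC1=O | intermediate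
7 | 4-tert-butyl 1-ethyl (2R)-2-pentylbutanedioate | CCCCC[C@H](CC(=O)OC(C)(C)C)C(=O)OCC | intermediate
8 | lithium enolate of tert-butyl (3R)-3-(2,2-dibromoacetyl)octanoate | CCCCC[C@H](CC(=O)OC(C)(C)C)C([O-])=C(Br)Br.[Li+] | intermediate (not isolated)
9 | lithium 2-[(3R)-1-tert-butoxy-1-oxooctan-3-yl]ethynolate | CCCCC[C@H](CC(=O)OC(C)(C)C)C#C[O-].[Li+] | intermediate (not isolated)
10 | tert-butyl (3R)-3-[2-(triisopropylsilyloxy)ethynyl]octanoate | CCCCC[C@H](CC(=O)OC(C)(C)C)C#CO[Si](C(C)C)(C(C)C)C(C)C | intermediate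
11 | tert-butyl (3R)-3-[4-oxo-2-(triisopropylsilyloxy)cyclobut-1-en-1-yl]octanoate | CCCCC[C@H](CC(=O)OC(C)(C)C)C1=C(O[Si](C(C)C)(C(C)C)C(C)C)CC1=O | intermediate
12 | chloroacetaldehyde dimethyl acetal (2-chloro-1,1-dimethoxyethane) | COC(CCl)OC | starting material
13 | 1-bromo-3-methylbut-2-ene | CC(C)=CCBr | starting material
14 | lithium methoxyacetylide | COC#[C-].[Li+] | intermediate (not isolated)
15 | 1-methoxy-5-methylhex-4-en-1-yne | COC#CCC=C(C)C | intermediate
16 | tert-butyl (3R)-3-[1-oxo-3-(triisopropylsilyloxy)buta-1,3-dien-2-yl]octanoate (silyloxyvinylketene) | CCCCC[C@H](CC(=O)OC(C)(C)C)C(=C=O)C(=C)O[Si](C(C)C)(C(C)C)C(C)C | intermediate (not isolated)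
17 | tert-butyl (3R)-3-[3-methoxy-2-(3-methylbut-2-enyl)-4-oxo-1-[1-(triisopropylsilyloxy)ethenyl]cyclobut-2-en-1-yl]octanoate (both ring epimers) | CCCCC[C@H](CC(=O)OC(C)(C)C)C1(C(=C)O[Si](C(C)C)(C(C)C)C(C)C)C(=O)C(CC=C(C)C)=C1OC | intermediate (not isolated)
18 | dienylketene from 17, with the ketenyl and silyloxyvinyl groups cis on the central double bond | CCCCC[C@H](CC(=O)OC(C)(C)C)/C(C(=C)O[Si](C(C)C)(C(C)C)C(C)C)=C(\OC)C(CC=C(C)C)=C=O | intermediate (not isolated)
19 | cyclohexa-2,4-dienone tautomer of 20 | CCCCC[C@H](CC(=O)OC(C)(C)C)C1=C(O[Si](C(C)C)(C(C)C)C(C)C)CC(=O)C(CC=C(C)C)=C1OC | intermediate (not isolated)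
20 | tert-butyl (3R)-3-[4-hydroxy-2-methoxy-3-(3-methylbut-2-enyl)-6-(triisopropylsilyloxy)phenyl]octanoate | CCCCC[C@H](CC(=O)OC(C)(C)C)c1c(O[Si](C(C)C)(C(C)C)C(C)C)cc(O)c(CC=C(C)C)c1OC | intermediate
21 | tert-butyl (3R)-3-[4-hydroxy-3-(hydroxymethyl)-6-methoxy-5-(3-methylbut-2-enyl)-2-(triisopropylsilyloxy)phenyl]octanoate | CCCCC[C@H](CC(=O)OC(C)(C)C)c1c(O[Si](C(C)C)(C(C)C)C(C)C)c(CO)c(O)c(CC=C(C)C)c1OC | intermediate (not isolated)
22 | tert-butyl (3R)-3-[3-formyl-4-hydroxy-6-methoxy-5-(3-methylbut-2-enyl)-2-(triisopropylsilyloxy)phenyl]octanoate | CCCCC[C@H](CC(=O)OC(C)(C)C)c1c(O[Si](C(C)C)(C(C)C)C(C)C)c(C=O)c(O)c(CC=C(C)C)c1OC | intermediate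
23 | (E)-2-bromobut-2-ene | C/C=C(\C)Br | starting material
24 | (Z)-but-2-en-2-yllithium (methyl groups cis) | C/C=C(\C)[Li] | intermediate (not isolated)
25 | tert-butyl (3R)-3-[4-hydroxy-3-[(E)-1-hydroxy-2-methylbut-2-enyl]-6-methoxy-5-(3-methylbut-2-enyl)-2-(triisopropylsilyloxy)phenyl]octanoate (both carbinol epimers) | CCCCC[C@H](CC(=O)OC(C)(C)C)c1c(O[Si](C(C)C)(C(C)C)C(C)C)c(C(O)/C(C)=C/C)c(O)c(CC=C(C)C)c1OC | intermediate
26 | tert-butyl (3R)-3-[4-hydroxy-6-methoxy-3-[(E)-2-methylbut-2-enoyl]-5-(3-methylbut-2-enyl)-2-(triisopropylsilyloxy)phenyl]octanoate | CCCCC[C@H](CC(=O)OC(C)(C)C)c1c(O[Si](C(C)C)(C(C)C)C(C)C)c(C(=O)/C(C)=C/C)c(O)c(CC=C(C)C)c1OC | intermediate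
27 | tert-butyl (3R)-3-[(2S,3R)-7-methoxy-2,3-dimethyl-8-(3-methylbut-2-enyl)-4-oxo-5-(triisopropylsilyloxy)-2,3-dihydrochromen-6-yl]octanoate | CCCCC[C@H](CC(=O)OC(C)(C)C)c1c(O[Si](C(C)C)(C(C)C)C(C)C)c2c(c(CC=C(C)C)c1OC)O[C@@H](C)[C@@H](C)C2=O | intermediate
28 | (3R)-3-[(2S,3R)-7-methoxy-2,3-dimethyl-8-(3-methylbut-2-enyl)-4-oxo-5-(triisopropylsilyloxy)-2,3-dihydrochromen-6-yl]octanoic acid | CCCCC[C@H](CC(=O)O)c1c(O[Si](C(C)C)(C(C)C)C(C)C)c2c(c(CC=C(C)C)c1OC)O[C@@H](C)[C@@H](C)C2=O | intermediate
29 | (3R)-3-[(2S,3R)-5-hydroxy-7-methoxy-2,3-dimethyl-8-(3-methylbut-2-enyl)-4-oxo-2,3-dihydrochromen-6-yl]octanoic acid | CCCCC[C@H](CC(=O)O)c1c(O)c2c(c(CC=C(C)C)c1OC)O[C@@H](C)[C@@H](C)C2=O | target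

**Step count**

Total: 13 steps. Longest linear sequence: 12 steps (steps 1–5 and 7–13); step 6 is a one-step branch.

**Steps most likely to fail**

Step 7. The donor-substituted cyclobutenone may open only at temperatures where ketene 16 is consumed by self-condensation and by acylation of the product phenol faster than the ynol ether captures it. The fallback sets out from 15 and 11 and comes back at 20, replacing the ynol ether by a far more nucleophilic two-carbon partner. Sodium methoxide-catalysed addition of methanol to 15 should give the ketene acetal 1,1-dimethoxy-5-methylhexa-1,4-diene F1. Heating 11 with F1 in toluene should give, by ketene–ketene acetal [2+2] cycloaddition, the cyclobutanone tert-butyl (3R)-3-[2,2-dimethoxy-3-(3-methylbut-2-enyl)-4-oxo-1-[1-(triisopropylsilyloxy)ethenyl]cyclobutyl]octanoate F2. β-Elimination of methanol from F2 gives 17, which is isolated and thermolysed on its own to 20 by the same ring opening and 6π closure.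

Step 4. The tert-butyl ester may be lost by attack of n-BuLi or by condensation of its enolate, and the α-centre may erode through deprotonation during ynolate formation. The fallback sets out from 6 and comes back at 11, avoiding organolithium reagents altogether. Cleavage of the auxiliary with LiOH/H2O2 gives (2R)-2-(2-tert-butoxy-2-oxoethyl)heptanoic acid F3. Activation with isobutyl chloroformate and N-methylmorpholine followed by diazomethane gives tert-butyl (3R)-3-(2-diazoacetyl)octanoate F4. Photochemical Wolff rearrangement of F4 in the presence of ethoxyacetylene gives, with retention at the migrating carbon, the alkylketene tert-butyl (3R)-3-(2-oxoethenyl)octanoate F5. F5 is trapped in a [2+2] cycloaddition as tert-butyl (3R)-3-(2-ethoxy-4-oxocyclobut-2-en-1-yl)octanoate F6. Dilute aqueous HCl in THF hydrolyses the enol ether to the enolised 1,3-dione tert-butyl (3R)-3-(2-hydroxy-4-oxocyclobut-1-en-1-yl)octanoate F7, and O-silylation with i-Pr3SiOTf and Et3N gives 11.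

Step 11. Ion pairing of the hindered phenol beside the bulky silyl ether may be too loose for good facial selectivity, and the enol may be protonated partly on the wrong face or the product may epimerise to the trans isomer. The fallback sets out from 22 and comes back at 27, replacing the oxygen nucleophile by a reagent-controlled carbon nucleophile. Addition of EtMgBr to 22 (phenol first deprotonated) gives tert-butyl (3R)-3-[4-hydroxy-3-(1-hydroxypropyl)-6-methoxy-5-(3-methylbut-2-enyl)-2-(triisopropylsilyloxy)phenyl]octanoate F8. MnO2 oxidation gives the propiophenone tert-butyl (3R)-3-[4-hydroxy-6-methoxy-5-(3-methylbut-2-enyl)-3-propanoyl-2-(triisopropylsilyloxy)phenyl]octanoate F9. Heating with Me2NCH(OMe)2 gives the enaminone tert-butyl (3R)-3-[3-[3-(dimethylamino)-2-methylprop-2-enoyl]-4-hydroxy-6-methoxy-5-(3-methylbut-2-enyl)-2-(triisopropylsilyloxy)phenyl]octanoate F10. F10 closes with loss of dimethylamine to the chromone tert-butyl (3R)-3-[7-methoxy-3-methyl-8-(3-methylbut-2-enyl)-4-oxo-5-(triisopropylsilyloxy)chromen-6-yl]octanoate F11. Enantioselective conjugate addition of MeMgBr catalysed by CuBr·SMe2 and a chiral ferrocenyl diphosphine at −78 °C gives the bromomagnesium enolate of tert-butyl (3R)-3-[(2S)-7-methoxy-2,3-dimethyl-8-(3-methylbut-2-enyl)-4-oxo-5-(triisopropylsilyloxy)-2H-chromen-6-yl]octanoate F12. Protonation of F12 at −78 °C with 2,6-di-tert-butylphenol, anti to the C2 methyl, gives 27.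

**Further compounds**

F1 | step 7 | 1,1-dimethoxy-5-methylhexa-1,4-diene | COC(OC)=CCC=C(C)C
F2 | step 7 | tert-butyl (3R)-3-[2,2-dimethoxy-3-(3-methylbut-2-enyl)-4-oxo-1-[1-(triisopropylsilyloxy)ethenyl]cyclobutyl]octanoate | CCCCC[C@H](CC(=O)OC(C)(C)C)C1(C(=C)O[Si](C(C)C)(C(C)C)C(C)C)C(=O)C(CC=C(C)C)C1(OC)OC
F3 | step 4 | (2R)-2-(2-tert-butoxy-2-oxoethyl)heptanoic acid | CCCCC[C@H](CC(=O)OC(C)(C)C)C(=O)O
F4 | step 4 | tert-butyl (3R)-3-(2-diazoacetyl)octanoate | CCCCC[C@H](CC(=O)OC(C)(C)C)C(=O)C=[N+]=[N-]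
F5 | step 4 | tert-butyl (3R)-3-(2-oxoethenyl)octanoate | CCCCC[C@H](CC(=O)OC(C)(C)C)C=C=O
F6 | step 4 | tert-butyl (3R)-3-(2-ethoxy-4-oxocyclobut-2-en-1-yl)octanoate | CCCCC[C@H](CC(=O)OC(C)(C)C)C1C(=O)C=C1OCC
F7 | step 4 | tert-butyl (3R)-3-(2-hydroxy-4-oxocyclobut-1-en-1-yl)octanoate | CCCCC[C@H](CC(=O)OC(C)(C)C)C1=C(O)CC1=O
F8 | step 11 | tert-butyl (3R)-3-[4-hydroxy-3-(1-hydroxypropyl)-6-methoxy-5-(3-methylbut-2-enyl)-2-(triisopropylsilyloxy)phenyl]octanoate | CCCCC[C@H](CC(=O)OC(C)(C)C)c1c(O[Si](C(C)C)(C(C)C)C(C)C)c(C(O)CC)c(O)c(CC=C(C)C)c1OC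
F9 | step 11 | tert-butyl (3R)-3-[4-hydroxy-6-methoxy-5-(3-methylbut-2-enyl)-3-propanoyl-2-(triisopropylsilyloxy)phenyl]octanoate | CCCCC[C@H](CC(=O)OC(C)(C)C)c1c(O[Si](C(C)C)(C(C)C)C(C)C)c(C(=O)CC)c(O)c(CC=C(C)C)c1OC
F10 | step 11 | tert-butyl (3R)-3-[3-[3-(dimethylamino)-2-methylprop-2-enoyl]-4-hydroxy-6-methoxy-5-(3-methylbut-2-enyl)-2-(triisopropylsilyloxy)phenyl]octanoate | CCCCC[C@H](CC(=O)OC(C)(C)C)c1c(O[Si](C(C)C)(C(C)C)C(C)C)c(C(=O)C(C)=CN(C)C)c(O)c(CC=C(C)C)c1OC
F11 | step 11 | tert-butyl (3R)-3-[7-methoxy-3-methyl-8-(3-methylbut-2-enyl)-4-oxo-5-(triisopropylsilyloxy)chromen-6-yl]octanoate | CCCCC[C@H](CC(=O)OC(C)(C)C)c1c(O[Si](C(C)C)(C(C)C)C(C)C)c2c(c(CC=C(C)C)c1OC)OC=C(C)C2=O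
F12 | step 11 | bromomagnesium enolate of tert-butyl (3R)-3-[(2S)-7-methoxy-2,3-dimethyl-8-(3-methylbut-2-enyl)-4-oxo-5-(triisopropylsilyloxy)-2H-chromen-6-yl]octanoate | CCCCC[C@H](CC(=O)OC(C)(C)C)c1c(O[Si](C(C)C)(C(C)C)C(C)C)c2c(c(CC=C(C)C)c1OC)O[C@@H](C)C(C)=C2O[Mg]Br
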